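The meeting took up the gamma run first, the neighbour of this flask with half the substrate charge at the same gas and catalyst.

- gamma: left-handed substrate 1 mM; right-handed substrate 1 mM; gas 0.44 mM (held); catalyst 10 µM; run made earlier
- flask: left-handed substrate 2.0 mM; gas 0.44 mM (held); catalyst 10 µM; right-handed substrate 2.0 mM

gamma run (percent of the left-handed substrate and right-handed substrate together charged)

| time / s | left-handed product / % | left-handed substrate / % |
|---|---|---|
| 10.0 | 6.1 | 44.2 |
| 15.0 | 9.3 | 39.8 |
| 25.0 | 17.7 | 31.0 |
| 40.0 | 27.8 | 21.6 |
| 80.0 | 43.9 | 3.1 |
| 120 | 50.6 | 0.5 |

(readings scatter by 1 percentage point)

- catalyst is single-handed; left-handed substrate and right-handed substrate are mirror images of each other, charged as a racemate, each of them at the stated concentration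
- the numbers in the tables scatter with a standard deviation of 1 percentage point
- at the start none of the gas is in solution
- no earlier run changes the charge of catalyst; that part of a forecast is a guess

- factor on the rate of making left-handed product when 50% of the left-handed substrate and right-handed substrate together are converted if catalyst is charged twice over
- factor on the rate when 50% of the left-handed substrate and right-handed substrate together are converted if catalyst is charged at 1.0 µM instead

The kinetics chemist pointed out that left-handed product in the gamma run climbed nearly straight from 9.3% at 15.0 s to 27.8% at 40.0 s, while left-handed substrate fell to about half of its reading, a zero-order stretch, and she proposed carrying the pace W = 0.888 mM/min, the left-handed product made per minute along that stretch.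

The process chemist answered that, taking one gas per product, W would use up a saturated solution in 29.7 s, a lifetime shorter than the 80.0 s the gamma run needed to bring left-handed substrate down to 3.1%, so gas has to keep entering during the run.

The kinetics chemist replied that a catalyst working flat out would draw the same straight line, and that the gamma run cannot tell the two apart. The meeting's own reckoning nevertheless took the straight stretch to be held by the entry of gas rather than by catalyst at work, with W counting just the part of that entry that ends as left-handed product, since the gamma run has no readings of what right-handed substrate takes, so left-handed product in this flask should be made near W, doubling the catalyst should give a factor close to one, and the 1.0 µM charge stayed a guess below one.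

The forecast differs, giving 1.9 and 0.11, on the ground that “At a fixed composition the rate should therefore scale with catalyst, roughly first order”.

The flask gives 1.07 for the doubled charge and 0.578 for the 1.0 µM charge.

    reagent + catalyst + left-handed substrate → catalyst + left-handed product (k = 6.50 × 10⁷ /M²/s)
    reagent + catalyst + right-handed substrate → catalyst + right-handed product (k = 2.80 × 10⁷ /M²/s)
    2 catalyst ⇌ resting dimer, settled at all times (K = 2.60 × 10⁵ /M)
    gas ⇌ reagent, rate k4*(csat - [reagent]) (kL = 0.0680 /s)

At 1.43 min in this flask, reagent, the dissolved gas, is made 1.04 times as fast as it is used up. The rate of 0.797 mM/min at 1.33 min is 0.898 of W, and W run for 1.00 min gives 0.888 mM, against 1.00 mM of left-handed product standing in this flask at that time.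

The earlier runs and the new flask stem from a simulated flask with made-up constants; the scatter is artificial.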